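**Retrosynthetic overview**
1. The C3-C1' bond is cut last (Suzuki-Miyaura). This gives a 3-iodochromone (rings A and C, from 2,4-dihydroxyacetophenone) and a C1' boronate of the chroman (rings B and D).
2. Ring D is cut at O-CMe2 and CH2-CH2 by a retro-[4+2] to isobutene and an ortho-quinone methide. The quinone methide comes from a salicyl alcohol whose carbinol carbon is the formyl carbon of 2,4,6-trihydroxybenzaldehyde.
3. Feature used: the benzylic CH2 of ring D sits on C3' of ring B, between the C2' methoxy group and the C4' ring oxygen. Only O4' can therefore become the quinone methide oxygen; O6', para to that carbon, stays capped.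
4. The C1' bromine is set before ring D exists, ortho to the one free phenol, which is then methylated to C2'-OMe. In a halogen-free chroman the C-H between the ring oxygen and O6' would be expected to compete in metalation or halogenation.
5. Ring order: B (bought), D (step 6), A (bought), C (step 10), then union and deprotection.

Key step: step 6

Remark on numbering and stereochemistry: primed locants refer to ring B of the isoflavone. C1', C2', C3', C4', C5' and C6' are C6, C5, C4a, C8a, C8 and C7 of the chroman. The target has no stereocentre, and rotation about C3-C1' is assumed to be free at room temperature.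

Step 1
Reactants: 1 2,4,6-trihydroxybenzaldehyde
Product: 2 2-hydroxy-4,6-bis(methoxymethoxy)benzaldehyde
Conditions: MOMCl (2.1 equiv), i-Pr2NEt, CH2Cl2, 0 °C to rt
Reagents that add atoms: chloromethyl methyl ether (MOMCl), COCCl
Why: In this Williamson-type O-alkylation the para hydroxyl and one ortho hydroxyl react, and the remaining ortho hydroxyl is held in a hydrogen bond to the formyl oxygen and should stay free.

Step 2
Reactants: 2 2-hydroxy-4,6-bis(methoxymethoxy)benzaldehyde
Product: 3 3-bromo-2-hydroxy-4,6-bis(methoxymethoxy)benzaldehyde
Conditions: NBS (1.0 equiv), DMF, 0 °C, dark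
Reagents that add atoms: N-bromosuccinimide, O=C1CCC(=O)N1Br
Why: In this electrophilic aromatic bromination the free phenol directs ortho and C3 has the small OH as neighbour while C5 lies between two MOM ethers, which is the orientation known for 2-hydroxy-4,6-dialkoxyaryl carbonyl compounds.

Step 3
Reactants: 3 3-bromo-2-hydroxy-4,6-bis(methoxymethoxy)benzaldehyde
Product: 4 3-bromo-2-methoxy-4,6-bis(methoxymethoxy)benzaldehyde
Conditions: MeI, K2CO3, DMF, rt to 40 °C
Reagents that add atoms: iodomethane, CI
Why: Williamson methylation of the only free phenol should proceed because the small electrophile tolerates the two ortho neighbours, and it fixes the methoxy group next to the bromine (future C2'-OMe beside C1').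

Step 4
Reactants: 4 3-bromo-2-methoxy-4,6-bis(methoxymethoxy)benzaldehyde
Product: 5 3-bromo-6-hydroxy-2-methoxy-4-(methoxymethoxy)benzaldehyde
Conditions: MgBr2·OEt2 (1.5 equiv), CH2Cl2/Et2O, 0 °C to rt; aq. NH4Cl
Reagents that add atoms: none
Why: In this chelation-assisted Lewis acid cleavage of an aryl ether ortho to a carbonyl group, magnesium binds the formyl oxygen and the C6 acetal oxygen, so bromide should remove only that MOM group while the unchelated C4 MOM ether and the far less labile C2 methyl ether stay.

Step 5
Reactants: 5 3-bromo-6-hydroxy-2-methoxy-4-(methoxymethoxy)benzaldehyde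
Product: 6 4-bromo-2-(hydroxymethyl)-3-methoxy-5-(methoxymethoxy)phenol
Conditions: NaBH4, THF/MeOH, 0 °C; neutral quench (aq. NH4Cl), used without delay
Reagents that add atoms: none
Why: In this borohydride reduction of the aldehyde, the low temperature and neutral work-up should keep the electron-rich salicyl alcohol from ionising early, which would lead to over-reduction or oligomers.

Step 6
Reactants: 6 4-bromo-2-(hydroxymethyl)-3-methoxy-5-(methoxymethoxy)phenol; 7 isobutene
Product: 9 6-bromo-5-methoxy-7-(methoxymethoxy)-2,2-dimethylchroman, via ortho-quinone methide 8 (not isolated)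
Conditions: isobutene (ca. 50 equiv, condensed in at -78 °C), toluene (0.03 M in 6), sealed steel autoclave, 150 °C
Reagents that add atoms: none
Why: Heating expels water from the ortho-hydroxybenzyl alcohol, helped by the oxygen donors ortho and para to the benzylic carbon, and gives ortho-quinone methide 8, an oxadiene made of O4', C4', C3' and the exocyclic CH2. This adds isobutene in an asynchronous inverse-electron-demand hetero-Diels-Alder reaction, the known thermal chroman synthesis from salicyl alcohols and simple alkenes, and rearomatisation of ring B makes the addition irreversible. Ring D closes in this intermolecular [4+2] mode, with the CH2-CH2 bond (C4-C3 of the chroman) forming ahead of the O1-C2 bond. No stereocentre is formed. The orientation of the alkene follows from the build-up of positive charge on its tertiary carbon, so the CMe2 carbon ends on oxygen; the choice of oxygen is fixed because O2' is methylated and O6', para to the benzylic carbon, is capped as a MOM ether, so neither a second ortho- nor a para-quinone methide can form. The competition to be won is against self-condensation of 8 (dimerisation, or attack by the free C5'-H position of another molecule), which should be held back by high dilution of 6, a large excess of alkene, and the bromine that occupies C1' and twists the C2' methoxy group out of conjugation.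

Step 7
Reactants: 9 6-bromo-5-methoxy-7-(methoxymethoxy)-2,2-dimethylchroman
Product: 11 2-[5-methoxy-7-(methoxymethoxy)-2,2-dimethylchroman-6-yl]-4,4,5,5-tetramethyl-1,3,2-dioxaborolane, via aryllithium 10 (not isolated)
Conditions: n-BuLi (1.1 equiv), THF, -78 °C; i-PrOBpin, -78 °C to rt; aq. NH4Cl
Reagents that add atoms: 2-isopropoxy-4,4,5,5-tetramethyl-1,3,2-dioxaborolane, CC(C)OB1OC(C)(C)C(C)(C)O1; n-butyllithium, [Li]CCCC (supplies the lithium of 10 only)
Why: Bromine-lithium exchange is faster than any deprotonation at -78 °C and places the metal at C6 only, and the aryllithium, held by its two flanking oxygens, should be trapped cleanly by the borate ester (borylation).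

Step 8
Reactants: 12 2,4-dihydroxyacetophenone
Product: 13 1-[2-hydroxy-4-(methoxymethoxy)phenyl]ethanone
Conditions: MOMCl (1.1 equiv), i-Pr2NEt, CH2Cl2, 0 °C to rt
Reagents that add atoms: chloromethyl methyl ether (MOMCl), COCCl
Why: This selective Williamson-type O-alkylation should cap only the para hydroxyl, because the ortho hydroxyl is hydrogen-bonded to the ketone.

Step 9
Reactants: 13 1-[2-hydroxy-4-(methoxymethoxy)phenyl]ethanone
Product: 14 (E)-3-(dimethylamino)-1-[2-hydroxy-4-(methoxymethoxy)phenyl]prop-2-en-1-one
Conditions: DMF-DMA (2 equiv), toluene, 95 °C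
Reagents that add atoms: N,N-dimethylformamide dimethyl acetal, COC(OC)N(C)C
Why: Condensation of the methyl ketone with the amide acetal gives the enaminone, and the E geometry is the conjugated, less crowded form.

Step 10
Reactants: 14 (E)-3-(dimethylamino)-1-[2-hydroxy-4-(methoxymethoxy)phenyl]prop-2-en-1-one
Product: 15 3-iodo-7-(methoxymethoxy)-4H-chromen-4-one
Conditions: I2 (1.2 equiv), pyridine, CHCl3, rt; aq. Na2S2O3
Reagents that add atoms: iodine, II
Why: In this iodocyclisation, iodine attacks the nucleophilic alpha carbon of the enaminone, the phenol oxygen adds to the iminium carbon and dimethylamine leaves, which closes ring C with iodine at C3 under non-acidic conditions that spare the MOM ether.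

Step 11
Reactants: 11 2-[5-methoxy-7-(methoxymethoxy)-2,2-dimethylchroman-6-yl]-4,4,5,5-tetramethyl-1,3,2-dioxaborolane; 15 3-iodo-7-(methoxymethoxy)-4H-chromen-4-one
Product: 16 7-(methoxymethoxy)-3-[5-methoxy-7-(methoxymethoxy)-2,2-dimethylchroman-6-yl]-4H-chromen-4-one
Conditions: Pd(OAc)2 (5 mol %), SPhos (10 mol %), K3PO4 (3 equiv), toluene/H2O (10:1), 80 °C
Reagents that add atoms: none
Why: This Suzuki-Miyaura coupling of a 3-iodochromone is the standard isoflavone assembly, and the bulky electron-rich biaryl phosphine on zerovalent palladium is chosen because it couples boronates with two ortho alkoxy groups before they lose boron.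

Step 12
Reactants: 16 7-(methoxymethoxy)-3-[5-methoxy-7-(methoxymethoxy)-2,2-dimethylchroman-6-yl]-4H-chromen-4-one
Product: 17 glycyrrhizaisoflavone C, 7-hydroxy-3-(7-hydroxy-5-methoxy-2,2-dimethylchroman-6-yl)-4H-chromen-4-one
Conditions: 3 M HCl, MeOH, 50 °C
Reagents that add atoms: none
Why: Acid-catalysed acetal methanolysis should remove both MOM groups while the aryl methyl ether, the pyrone and ring D stay, since any reversible opening of ring D could re-close only on O4'.

**Compound list**
1 | 2,4,6-trihydroxybenzaldehyde | O=Cc1c(O)cc(O)cc1O | starting material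
2 | 2-hydroxy-4,6-bis(methoxymethoxy)benzaldehyde | O=Cc1c(O)cc(OCOC)cc1OCOC | intermediate
3 | 3-bromo-2-hydroxy-4,6-bis(methoxymethoxy)benzaldehyde | O=Cc1c(O)c(Br)c(OCOC)cc1OCOC | intermediate
4 | 3-bromo-2-methoxy-4,6-bis(methoxymethoxy)benzaldehyde | O=Cc1c(OC)c(Br)c(OCOC)cc1OCOC | intermediate
5 | 3-bromo-6-hydroxy-2-methoxy-4-(methoxymethoxy)benzaldehyde | O=Cc1c(OC)c(Br)c(OCOC)cc1O | intermediate
6 | 4-bromo-2-(hydroxymethyl)-3-methoxy-5-(methoxymethoxy)phenol | OCc1c(OC)c(Br)c(OCOC)cc1O | intermediate
7 | isobutene (2-methylpropene) | C=C(C)C | starting material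
8 | 4-bromo-5-methoxy-3-(methoxymethoxy)-6-methylidenecyclohexa-2,4-dien-1-one (ortho-quinone methide, not isolated) | C=C1C(=O)C=C(OCOC)C(Br)=C1OC | intermediate
9 | 6-bromo-5-methoxy-7-(methoxymethoxy)-2,2-dimethylchroman | COc1c(Br)c(OCOC)cc2OC(C)(C)CCc12 | intermediate
10 | [5-methoxy-7-(methoxymethoxy)-2,2-dimethylchroman-6-yl]lithium (not isolated) | COc1c([Li])c(OCOC)cc2OC(C)(C)CCc12 | intermediate
11 | 2-[5-methoxy-7-(methoxymethoxy)-2,2-dimethylchroman-6-yl]-4,4,5,5-tetramethyl-1,3,2-dioxaborolane | COc1c(B3OC(C)(C)C(C)(C)O3)c(OCOC)cc2OC(C)(C)CCc12 | intermediate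
12 | 2,4-dihydroxyacetophenone | CC(=O)c1ccc(O)cc1O | starting material
13 | 1-[2-hydroxy-4-(methoxymethoxy)phenyl]ethanone | CC(=O)c1ccc(OCOC)cc1O | intermediate
14 | (E)-3-(dimethylamino)-1-[2-hydroxy-4-(methoxymethoxy)phenyl]prop-2-en-1-one | CN(C)/C=C/C(=O)c1ccc(OCOC)cc1O | intermediate
15 | 3-iodo-7-(methoxymethoxy)-4H-chromen-4-one | O=c1c(I)coc2cc(OCOC)ccc12 | intermediate
16 | 7-(methoxymethoxy)-3-[5-methoxy-7-(methoxymethoxy)-2,2-dimethylchroman-6-yl]-4H-chromen-4-one | COCOc1ccc2c(c1)occ(-c1c(OC)c3c(cc1OCOC)OC(C)(C)CC3)c2=O | intermediate
17 | glycyrrhizaisoflavone C | COc1c2c(cc(O)c1-c1coc3cc(O)ccc3c1=O)OC(C)(C)CC2 | target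

**Step count**
- Total steps: 12.
- Longest linear sequence: 9 (steps 1 to 7, then 11 and 12).

**Steps most likely to fail**

1. **Step 6.**
 - What may go wrong: the donor-stabilised quinone methide may dimerise, or be attacked at its methylene carbon by the free C5'-H position of unreacted material. If either is faster than addition of the weakly nucleophilic, unactivated alkene, oligomerisation consumes the substrate.
 - Fallback: ring D is closed by an intramolecular pericyclic step. The fallback sets out from aldehyde 5. 2-Methylprop-1-enylmagnesium bromide (2.5 equiv, THF, 0 °C) should add to the formyl group and give racemic 4-bromo-2-(1-hydroxy-3-methylbut-2-en-1-yl)-3-methoxy-5-(methoxymethoxy)phenol F1. Warming this in toluene should bring about loss of water and oxa-6π ring closure to 6-bromo-5-methoxy-7-(methoxymethoxy)-2,2-dimethyl-2H-chromene F2. Hydrogenation of its C3=C4 bond (H2, PtO2, EtOAc, a catalyst that should spare the aryl bromide) comes back to the route at 9.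

2. **Step 11.**
 - What may go wrong: protodeboronation of the boronate flanked by two alkoxy groups, slow transmetalation at this crowded carbon, and opening of the pyrone ring of the iodochromone by aqueous base.
 - Fallback: a Negishi coupling uses neither boron nor water. The fallback sets out from bromide 9, which is converted to aryllithium 10 as in step 7. ZnCl2 in THF then transmetalates it to chloro[5-methoxy-7-(methoxymethoxy)-2,2-dimethylchroman-6-yl]zinc F3. This is coupled in the same flask with 15 (Pd(OAc)2, SPhos, THF, 50 °C) and comes back to the route at 16.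

3. **Step 4.**
 - What may go wrong: poor discrimination between the two acetals, with loss of both MOM groups or a mixture of mono-ethers.
 - Fallback: the differentiation is moved from the cleavage to the protection. The fallback sets out from 4. HCl in MeOH removes both MOM groups and gives 3-bromo-4,6-dihydroxy-2-methoxybenzaldehyde F4. MOMCl (1.0 equiv) with i-Pr2NEt in CH2Cl2 at 0 °C should then cap only the acidic, unchelated C4 hydroxyl, because the C6 hydroxyl is tied to the formyl oxygen. This comes back to the route at 5.

**Further compounds**
F1 | step 6 | 4-bromo-2-(1-hydroxy-3-methylbut-2-en-1-yl)-3-methoxy-5-(methoxymethoxy)phenol (racemic) | COCOc1cc(O)c(C(O)C=C(C)C)c(OC)c1Br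
F2 | step 6 | 6-bromo-5-methoxy-7-(methoxymethoxy)-2,2-dimethyl-2H-chromene | COCOc1cc2OC(C)(C)C=Cc2c(OC)c1Br
F3 | step 11 | chloro[5-methoxy-7-(methoxymethoxy)-2,2-dimethylchroman-6-yl]zinc | COc1c([Zn]Cl)c(OCOC)cc2OC(C)(C)CCc12
F4 | step 4 | 3-bromo-4,6-dihydroxy-2-methoxybenzaldehyde | O=Cc1c(OC)c(Br)c(O)cc1O
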